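Start with an easy step: suppose each product made costs one solid reagent. Then the solid charge divided by the catalyst charge says how many turnovers the free catalyst can make before the solid reagent is used up. For the flask that gives 13.0; this ceiling N, solid reagent charged per free catalyst charged, is what we hold against the count n, product made per free catalyst charged.

in all of them: left-handed substrate 0.056 M; right-handed substrate 0.056 M; free catalyst 4.3 mM

| run | solid reagent | added ligand | remark | time |
|---|---|---|---|---|
| north | 0.028 M | 7 mM | run made earlier |  |
| south-east | 0.042 M | 7 mM | run made earlier |  |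
| north-east | 0.056 M | 14 mM | run made earlier |  |
| flask | 0.0560 M | 7.0 mM |  | 1.0 h |

| run | time / min | right-handed substrate / % | left-handed product / % | right-handed product / % | left-handed substrate / % |
|---|---|---|---|---|---|
| north | 10.0 | 48 | 7 | 1 | 47 |
| north | 20.0 | 44 | 13 | 3 | 39 |
| north | 30.0 | 48 | 15 | 7 | 40 |
| north | 40.0 | 46 | 12 | 4 | 40 |
| north | 50.0 | 47 | 16 | 5 | 31 |
| north | 60.0 | 45 | 13 | 7 | 33 |
| north | 80.0 | 46 | 19 | 6 | 31 |
| south-east | 6.00 | 46 | 6 | 4 | 45 |
| south-east | 8.00 | 46 | 1 | 4 | 38 |
| south-east | 12.0 | 49 | 7 | 1 | 40 |
| south-east | 20.0 | 43 | 12 | 4 | 41 |
| south-east | 30.0 | 48 | 14 | 4 | 36 |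
| south-east | 50.0 | 45 | 18 | 6 | 31 |
| south-east | 80.0 | 44 | 23 | 9 | 28 |
| north-east | 6.00 | 47 | 4 | 2 | 49 |
| north-east | 10.0 | 48 | 4 | 5 | 45 |
| north-east | 20.0 | 49 | 5 | 0 | 43 |
| north-east | 40.0 | 49 | 10 | 4 | 42 |
| north-east | 80.0 | 47 | 18 | 7 | 32 |

(each reading ± 2 percentage points)

- free catalyst is single-handed; left-handed substrate and right-handed substrate are mirror images of each other, charged as a racemate, each of them at the stated concentration
- solid, in amounts per volume of the solution: solid reagent
- at the start none of the solid reagent is in solution

- the largest share of what was charged as left-handed substrate and right-handed substrate together, at 1.0 h belongs to (right-handed substrate / left-handed product / right-handed product / left-handed substrate)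
- the largest share itself, whichever of these holds it, in percent of the left-handed substrate and right-handed substrate together charged

Two people stand at the board. Ben reads the last north row: within its scatter, n reads 6.51 against a north ceiling of 6.51. So he calls the solid reagent the limiting reagent and sends the flask to its ceiling, with half of the substrate converted.

Ada counts the other runs. The south-east run reads n = 6.25 at 50.0 min and 8.33 at 80.0 min, under its ceiling of 9.77. The north-east run has the flask's ceiling with twice the ligand, and it reads 6.51 at 80.0 min. So she expects pace to hold the flask under N at 1.0 h, and I side with her.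

The forecast sides with her too “It should follow the south-east run”, and names right-handed substrate at 44%.

The flask gives right-handed substrate at 39.7%, so the forecast is right within the margin.

    solid reagent ⇌ partner, rate k1*(cs1 - [partner]) while solid is left; crystals form when [partner] > cs1 (solubility = 40.0 mM, k = 1.10 min⁻¹)
    partner + free catalyst + left-handed substrate → free catalyst + left-handed product (k = 1700 M⁻² min⁻¹)
    free catalyst + added ligand ⇌ idle complex (K = 5500 M⁻¹, k = 340 M⁻¹ min⁻¹)
    partner + free catalyst + right-handed substrate → free catalyst + right-handed product (k = 540 M⁻² min⁻¹)
    2 free catalyst → spent catalyst (k = 5.60 M⁻¹ min⁻¹)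

In the flask, 48% of the charged left-handed substrate is left, less than the 79% of the right-handed substrate. The flask's count at 1.0 h is 9.42, below N, at 72.3% of the ceiling. Ben's view has its region: the flask left to 10.0 h counts 13.0, about N, and the neighbour charged with 0.0042 M of added ligand reaches at 1.0 h nearly all of the same ceiling, at 12.3.

The readings are calculated for substances that don't exist; scatter was added.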